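**Retrosynthetic overview**
- Structural feature: C19 (lactone C=O), C8 (acetyl C=O with its CH3), C7 (CH–OAc) and C6 (lactone O–CH) form a 2-methylbuta-1,3-diene unit bridging quaternary C4 and ring-fusion C5 of ring A. Reconnecting C19 to C8 gives a cyclohexene (ring C) whose C8–C19 glycol cleavage returns lactone carbonyl plus methyl ketone.
- Late disconnections: lactone O–C6 (carboxylate SN2 with inversion), C8–C19 (Pb(OAc)4 on the diol from osmylation of C7=C8), C9–C11 (2-(furan-3-yl)ethyllithium plus C9 aldehyde), C3=O removed.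
- Key disconnection: C4–C19 and C5–C6 by Diels–Alder addition of a 1-silyloxy-4-acetoxy-2-methylbutadiene to a 2,4-dimethyl-4-(silyloxymethyl)cyclohex-2-enone.
- Ring order: ring A (Michael/aldol annulation, sets C10), then ring C (cycloaddition, sets C4, C5 and provisional C6), then ring C opened, then the γ-lactone (ring B) closed last.

Key step: step 5

Remark: atoms carry the numbers of the target skeleton (ring A = C1–C5 and C10; C18, C20 = methyls on C4, C10; C19 = lactone carbonyl; C6 = lactone O–CH; C7 = CH–OAc; C8 = acetyl carbonyl; C9 = side-chain ketone); "upper face of ring C" is the face carrying the bonds C4–C3 and C5–C10; 2-(furan-3-yl)ethanol is assumed to be a catalogue compound.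

**Step 1**
Reactants: 1 2-methylpropane-1,3-diol
Product: 2 3-(tert-butyldimethylsilyloxy)-2-methylpropan-1-ol (racemic)
Conditions: NaH (1.0 equiv), THF, 0 °C to rt; then TBSCl
Reagents that add atoms: tert-butyldimethylsilyl chloride CC(C)(C)[Si](C)(C)Cl
Why: Monosilylation of a symmetric diol through its sparingly soluble mono-sodium alkoxide (McDougal protocol) should stop at one silyl group; the centre is racemic and is planarised in step 3.

**Step 2**
Reactants: 2 3-(tert-butyldimethylsilyloxy)-2-methylpropan-1-ol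
Product: 3 3-(tert-butyldimethylsilyloxy)-2-methylpropanal (racemic)
Conditions: DMP, CH2Cl2, 0 °C to rt
Reagents that add atoms: none
Why: Dess–Martin oxidation of a primary alcohol under non-basic conditions should give the aldehyde without β-elimination of the silyloxy group.

**Step 3**
Reactants: 3 3-(tert-butyldimethylsilyloxy)-2-methylpropanal; 4 pent-1-en-3-one
Product: 6 (S)-4-[(tert-butyldimethylsilyloxy)methyl]-2,4-dimethylcyclohex-2-en-1-one, via keto aldehyde 5 (not isolated)
Conditions: (S)-N-(4-dodecylphenylsulfonyl)pyrrolidine-2-carboxamide (20 mol%), 4 Å MS, ClCH2CH2Cl, rt; then LiOH, i-PrOH, rt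
Reagents that add atoms: none
Why: Enamine-catalysed Michael addition of the α-branched aldehyde to the vinyl ketone, with the sulfonamide N–H directing the enone to one enamine face (CH2OTBS trans to nitrogen), is expected to set C10 as in (R)-5, and base-mediated intramolecular aldol condensation then closes ring A (Robinson-type annulation); the catalyst antipode would be used should the sense prove opposite.

**Step 4**
Reactants: 7 (E)-4-acetoxy-2-methylbut-2-enal
Product: 8 (1E,3E)-4-acetoxy-1-(tert-butyldimethylsilyloxy)-2-methylbuta-1,3-diene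
Conditions: TBSOTf, Et3N, Et2O, 0 °C to rt
Reagents that add atoms: tert-butyldimethylsilyl trifluoromethanesulfonate CC(C)(C)[Si](C)(C)OS(=O)(=O)C(F)(F)F
Why: Soft enolisation (O-silylation, then γ-deprotonation at the acetoxy-bearing CH2) should give the silyl dienol ether, the s-trans enal leading to the 1E geometry and conjugation favouring the 3E enol acetate.

**Step 5**
Reactants: 6 (S)-4-[(tert-butyldimethylsilyloxy)methyl]-2,4-dimethylcyclohex-2-en-1-one; 8 (1E,3E)-4-acetoxy-1-(tert-butyldimethylsilyloxy)-2-methylbuta-1,3-diene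
Product: 9 cis-fused endo cycloadduct (C3 ketone; ring C = C4–C19H(OTBS)–C8(CH3)=C7H–C6H(OAc)–C5; OAc and OTBS on the upper face of ring C; C6 and C19 cis to the C10 methyl)
Conditions: Tf2NH (10 mol%), CH2Cl2, −78 to −40 °C; Et3N quench
Reagents that add atoms: none
Why: This is a normal-electron-demand [4+2] cycloaddition in which Tf2NH protodesilylates a trace of 8 to TBSNTf2, whose silyl cation binds the C3 carbonyl of 6 and lowers the LUMO of the C4=C5 alkene; the closest known reaction type is the triflimide (silyl triflimide)-catalysed Diels–Alder reaction of hindered cyclohex-2-enones with silyloxydienes. Ring C (six-membered carbocycle) closes by suprafacial addition of the s-cis diene termini across C4=C5 (C5–C6 leading, C4–C19 following), so the A/C fusion is necessarily cis. C4 and C5 are controlled by C10: the diene adds to the enone face anti to CH2OTBS and syn to the smaller C10 methyl, which places C6 and C19 cis to that methyl and C18 on the opposite face. C6 and C19 are controlled by the E,E geometry of 8 and the endo orientation of the diene over the activated C3 carbonyl, which puts OAc and OTBS cis to each other and to C3 (C6 is thus formed epimeric to the target and is inverted in step 21; C19 is destroyed in step 20). Regiochemistry follows from the stronger silyloxy donor, which makes the acetoxy-bearing terminus C6 the nucleophilic end that bonds to the β-carbon C5. The step needs regio-, facial and endo selectivity plus enough reactivity at the neopentyl C5, and relies on the donor difference, the CH3/CH2OTBS size difference and cationic activation to secure them.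

**Step 6**
Reactants: 9 cis-fused endo cycloadduct
Product: 10 C3 tosylhydrazone of 9
Conditions: TsNHNH2, PPTS (cat.), EtOH, 60 °C
Reagents that add atoms: 4-methylbenzenesulfonohydrazide Cc1ccc(cc1)S(=O)(=O)NN
Why: Acid-catalysed hydrazone formation should proceed even at this α-quaternary ketone on heating, and the allylic acetate and silyl ethers tolerate PPTS.

**Step 7**
Reactants: 10 C3 tosylhydrazone
Product: 11 C3-deoxy cycloadduct (C3H2; 6-OAc, 19-OTBS, C7=C8 unchanged)
Conditions: catecholborane, CHCl3, 0 °C to rt; then NaOAc·3H2O, reflux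
Reagents that add atoms: none
Why: Caglioti–Kabalka reductive deoxygenation (hydride addition to C=N, acetate-induced loss of sulfinate, N2 extrusion from the diazene) should give the methylene without touching C7=C8 or the ester.

**Step 8**
Reactants: 11 C3-deoxy cycloadduct
Product: 12 allylic alcohol (C6–OH, configuration unchanged)
Conditions: K2CO3, MeOH, rt
Reagents that add atoms: none
Why: Base-catalysed methanolysis (transesterification) removes the acetate while both silyl ethers are stable to carbonate in methanol.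

**Step 9**
Reactants: 12 allylic alcohol
Product: 13 6,7,8-triol (C7–OH and C8–OH on the lower face of ring C, trans to O6 and O19; C8 methyl on the upper face)
Conditions: OsO4 (10 mol%), NMO, acetone/H2O, rt
Reagents that add atoms: osmium tetroxide O=[Os](=O)(=O)=O; N-methylmorpholine N-oxide C[N+]1([O-])CCOCC1 (terminal oxygen source)
Why: Upjohn syn-dihydroxylation should occur on the face of C7=C8 anti to both allylic oxygens (C6–OH by Kishi's rule, C19–OTBS) and to ring A, which sets C7 in the target configuration and C8 (later destroyed).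

**Step 10**
Reactants: 13 6,7,8-triol
Product: 14 7,8-O-isopropylidene derivative (C6–OH free)
Conditions: 2,2-dimethoxypropane, PPTS (cat.), acetone, rt
Reagents that add atoms: 2,2-dimethoxypropane COC(C)(C)OC
Why: Acetonide formation should select the cis C7/C8 diol (cis-fused dioxolane) over the trans C6/C7 pair, singling out O6.

**Step 11**
Reactants: 14 7,8-O-isopropylidene alcohol
Product: 15 C6 mesylate
Conditions: MsCl, Et3N, CH2Cl2, 0 °C
Reagents that add atoms: methanesulfonyl chloride CS(=O)(=O)Cl
Why: Sulfene-mediated mesylation of the only free hydroxyl installs, with retention at C6, the leaving group for the final inversion.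

**Step 12**
Reactants: 15 C6 mesylate
Product: 16 primary alcohol (C9H2OH)
Conditions: HF·pyridine, pyridine, THF, 0 °C to rt
Reagents that add atoms: none
Why: Buffered fluoride desilylation should cleave the primary TBS ether much faster than the C19 TBS ether flanked by two fully substituted carbons, with acetonide and mesylate inert.

**Step 13**
Reactants: 16 primary alcohol
Product: 17 C9 aldehyde
Conditions: DMP, CH2Cl2, rt
Reagents that add atoms: none
Why: Dess–Martin oxidation gives the neopentyl aldehyde, which has no α-hydrogen and cannot epimerise.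

**Step 14**
Reactants: 18 2-(furan-3-yl)ethanol
Product: 19 3-(2-iodoethyl)furan
Conditions: I2, PPh3, imidazole, CH2Cl2, 0 °C to rt
Reagents that add atoms: iodine II
Why: Appel-type iodination of a primary alcohol under neutral conditions leaves the furan intact.

**Step 15**
Reactants: 19 3-(2-iodoethyl)furan; 17 C9 aldehyde
Product: 21 C9 carbinol CH(OH)CH2CH2(furan-3-yl) (both C9 epimers), via 2-(furan-3-yl)ethyllithium 20 (not isolated)
Conditions: t-BuLi (2.0 equiv), Et2O, −78 °C; then 17, −78 °C; NH4Cl (aq)
Reagents that add atoms: none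
Why: Iodine–lithium exchange gives the primary alkyllithium, whose 1,2-addition to the aldehyde at −78 °C should outpace attack on or deprotonation of the hindered mesylate; the new C9 carbinol centre forms as a mixture and is erased in step 16.

**Step 16**
Reactants: 21 C9 carbinol
Product: 22 C9 ketone
Conditions: DMP, CH2Cl2, rt
Reagents that add atoms: none
Why: Dess–Martin oxidation of the secondary alcohol is tolerated by furan, mesylate, acetonide and silyl ether.

**Step 17**
Reactants: 22 C9 ketone
Product: 23 7,8-diol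
Conditions: AcOH/THF/H2O (3:1:1), 45 °C
Reagents that add atoms: none
Why: Mild acid-catalysed acetonide hydrolysis should spare the 3-alkylfuran, the mesylate and the hindered C19 silyl ether.

**Step 18**
Reactants: 23 7,8-diol
Product: 24 C7 acetate (C8–OH free)
Conditions: Ac2O, pyridine, DMAP (cat.), CH2Cl2, 0 °C
Reagents that add atoms: acetic anhydride CC(=O)OC(C)=O
Why: DMAP-catalysed acylation esterifies the secondary C7–OH and leaves the tertiary C8–OH, and pyridine is too weak a base to close an epoxide onto the C6 mesylate.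

**Step 19**
Reactants: 24 C7 acetate
Product: 25 8,19-diol
Conditions: HF·pyridine, THF, 0 °C to rt
Reagents that add atoms: none
Why: Non-basic fluoride desilylation frees the hindered C19–OH without acetyl migration or elimination of the mesylate.

**Step 20**
Reactants: 25 8,19-diol
Product: 26 ring-C-opened keto aldehyde (C4–CHO; C5–C6H(OMs)–C7H(OAc)–C8(=O)CH3)
Conditions: Pb(OAc)4, K2CO3, CH2Cl2, −20 to 0 °C
Reagents that add atoms: none
Why: Criegee glycol cleavage, which also accepts trans-diols, opens ring C between C8 and C19 to the methyl ketone and a non-enolisable aldehyde, no other free glycol being present.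

**Step 21**
Reactants: 26 ring-C-opened keto aldehyde
Product: 28 CNP0170401.2 (target), via seco acid 27 (not isolated)
Conditions: NaClO2, NaH2PO4, 2-methylbut-2-ene, t-BuOH/H2O, 0 °C to rt; then NaHCO3, 40 °C
Reagents that add atoms: sodium chlorite [Na+].[O-]Cl=O
Why: Pinnick oxidation gives the C19 acid, whose carboxylate should close the γ-lactone by intramolecular SN2 displacement (5-exo-tet) of the C6 mesylate with inversion, setting C6, while bicarbonate keeps the C8 ketone un-enolised so that E1cB loss of mesylate should not compete.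

**Compound list**
1 | 2-methylpropane-1,3-diol | CC(CO)CO | starting material
2 | 3-(tert-butyldimethylsilyloxy)-2-methylpropan-1-ol (racemic) | CC(CO)CO[Si](C)(C)C(C)(C)C | intermediate
3 | 3-(tert-butyldimethylsilyloxy)-2-methylpropanal (racemic) | CC(C=O)CO[Si](C)(C)C(C)(C)C | intermediate
4 | pent-1-en-3-one | CCC(=O)C=C | starting material
5 | (R)-2-[(tert-butyldimethylsilyloxy)methyl]-2-methyl-5-oxoheptanal (not isolated) | O=C[C@@](C)(CO[Si](C)(C)C(C)(C)C)CCC(=O)CC | intermediate
6 | (S)-4-[(tert-butyldimethylsilyloxy)methyl]-2,4-dimethylcyclohex-2-en-1-one | CC1=C[C@@](C)(CO[Si](C)(C)C(C)(C)C)CCC1=O | intermediate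
7 | (E)-4-acetoxy-2-methylbut-2-enal | CC(=O)OC/C=C(C)/C=O | starting material
8 | (1E,3E)-4-acetoxy-1-(tert-butyldimethylsilyloxy)-2-methylbuta-1,3-diene | CC(=O)O/C=C/C(C)=C/O[Si](C)(C)C(C)(C)C | intermediate
9 | cis-fused endo cycloadduct: 5-acetoxy-8-(tert-butyldimethylsilyloxy)-4-[(tert-butyldimethylsilyloxy)methyl]-4,7,8a-trimethyl-3,4,4a,5,8,8a-hexahydronaphthalen-1(2H)-one (OAc and OTBS on the upper face of ring C; C6 and C19 cis to the C10 methyl) | CC(=O)O[C@H]1C=C(C)[C@@H](O[Si](C)(C)C(C)(C)C)[C@@]2(C)C(=O)CC[C@](C)(CO[Si](C)(C)C(C)(C)C)[C@@H]12 | intermediate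
10 | C3 tosylhydrazone of 9 | CC(=O)O[C@H]1C=C(C)[C@@H](O[Si](C)(C)C(C)(C)C)[C@@]2(C)C(=NNS(=O)(=O)c3ccc(C)cc3)CC[C@](C)(CO[Si](C)(C)C(C)(C)C)[C@@H]12 | intermediate
11 | C3-deoxy cycloadduct (C3H2) | CC(=O)O[C@H]1C=C(C)[C@@H](O[Si](C)(C)C(C)(C)C)[C@@]2(C)CCC[C@](C)(CO[Si](C)(C)C(C)(C)C)[C@@H]12 | intermediate
12 | allylic alcohol (C6–OH) | O[C@H]1C=C(C)[C@@H](O[Si](C)(C)C(C)(C)C)[C@@]2(C)CCC[C@](C)(CO[Si](C)(C)C(C)(C)C)[C@@H]12 | intermediate
13 | 6,7,8-triol (O7, O8 on the lower face of ring C) | O[C@H]1[C@H](O)[C@](C)(O)[C@@H](O[Si](C)(C)C(C)(C)C)[C@@]2(C)CCC[C@](C)(CO[Si](C)(C)C(C)(C)C)[C@@H]12 | intermediate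
14 | 7,8-O-isopropylidene derivative of 13 (C6–OH free) | O[C@H]1[C@@H]3OC(C)(C)O[C@]3(C)[C@@H](O[Si](C)(C)C(C)(C)C)[C@@]2(C)CCC[C@](C)(CO[Si](C)(C)C(C)(C)C)[C@@H]12 | intermediate
15 | C6 mesylate of 14 | CS(=O)(=O)O[C@H]1[C@@H]3OC(C)(C)O[C@]3(C)[C@@H](O[Si](C)(C)C(C)(C)C)[C@@]2(C)CCC[C@](C)(CO[Si](C)(C)C(C)(C)C)[C@@H]12 | intermediate
16 | primary alcohol (C9H2OH) | CS(=O)(=O)O[C@H]1[C@@H]3OC(C)(C)O[C@]3(C)[C@@H](O[Si](C)(C)C(C)(C)C)[C@@]2(C)CCC[C@](C)(CO)[C@@H]12 | intermediate
17 | C9 aldehyde | CS(=O)(=O)O[C@H]1[C@@H]3OC(C)(C)O[C@]3(C)[C@@H](O[Si](C)(C)C(C)(C)C)[C@@]2(C)CCC[C@](C)(C=O)[C@@H]12 | intermediate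
18 | 2-(furan-3-yl)ethanol | OCCc1ccoc1 | starting material
19 | 3-(2-iodoethyl)furan | ICCc1ccoc1 | intermediate
20 | 2-(furan-3-yl)ethyllithium (not isolated) | [Li]CCc1ccoc1 | intermediate
21 | C9 carbinol, both C9 epimers | CS(=O)(=O)O[C@H]1[C@@H]3OC(C)(C)O[C@]3(C)[C@@H](O[Si](C)(C)C(C)(C)C)[C@@]2(C)CCC[C@](C)(C(O)CCc4ccoc4)[C@@H]12 | intermediate
22 | C9 ketone | CS(=O)(=O)O[C@H]1[C@@H]3OC(C)(C)O[C@]3(C)[C@@H](O[Si](C)(C)C(C)(C)C)[C@@]2(C)CCC[C@](C)(C(=O)CCc4ccoc4)[C@@H]12 | intermediate
23 | 7,8-diol | CS(=O)(=O)O[C@H]1[C@H](O)[C@](C)(O)[C@@H](O[Si](C)(C)C(C)(C)C)[C@@]2(C)CCC[C@](C)(C(=O)CCc3ccoc3)[C@@H]12 | intermediate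
24 | C7 acetate (C8–OH free) | CS(=O)(=O)O[C@H]1[C@H](OC(C)=O)[C@](C)(O)[C@@H](O[Si](C)(C)C(C)(C)C)[C@@]2(C)CCC[C@](C)(C(=O)CCc3ccoc3)[C@@H]12 | intermediate
25 | 8,19-diol | CS(=O)(=O)O[C@H]1[C@H](OC(C)=O)[C@](C)(O)[C@@H](O)[C@@]2(C)CCC[C@](C)(C(=O)CCc3ccoc3)[C@@H]12 | intermediate
26 | ring-C-opened keto aldehyde (C4–CHO, C6–OMs, C7–OAc, C8 methyl ketone) | CC(=O)O[C@H](C(C)=O)[C@H](OS(C)(=O)=O)[C@H]1[C@@](C)(C=O)CCC[C@]1(C)C(=O)CCc2ccoc2 | intermediate
27 | seco acid (C4–CO2H, C6–OMs) (not isolated) | CC(=O)O[C@H](C(C)=O)[C@H](OS(C)(=O)=O)[C@H]1[C@@](C)(C(=O)O)CCC[C@]1(C)C(=O)CCc2ccoc2 | intermediate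
28 | CNP0170401.2 | CC(=O)O[C@H](C(C)=O)[C@H]1OC(=O)[C@@]2(C)CCC[C@](C)(C(=O)CCc3ccoc3)[C@@H]12 | target

**Step count**
Total: 21 steps. Longest linear sequence: 19 steps (steps 1–3, 5–13, 15–21).

**Steps most likely to fail**

Step 5 (cycloaddition). The neopentyl β-carbon C5 and the methyl-bearing α-carbon C4 may react so slowly that diene 8 is lost to protodesilylation or oligomerisation, or an open Michael adduct may form without ring closure. The fallback sets out from 6 and returns at 9, and reshapes the dienophile into a cation.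
- Enone 6 is ketalised (1,2-bis(trimethylsilyloxy)ethane, TMSOTf cat., CH2Cl2, −78 °C; no double-bond shift is possible because C10 is quaternary) to the allylic dioxolane (S)-8-[(tert-butyldimethylsilyloxy)methyl]-6,8-dimethyl-1,4-dioxaspiro[4.5]dec-6-ene F1.
- Catalytic TMSOTf opens F1 to the 2-alkoxyallyl (vinyl-oxocarbenium) cation, which adds diene 8 in an ionic, Gassman-type Diels–Alder reaction at −78 °C to give the C3 ethylene ketal of the cycloadduct F2.
- PPTS in wet acetone hydrolyses F2 to 9.

Step 3 (annulation). Enantioselectivity may erode because the two enamine geometries (CH3 or CH2OTBS cis to nitrogen) are poorly differentiated, and β-elimination of silanol may compete. The fallback sets out from 3 and 4 and returns at 6, replacing asymmetric catalysis by resolution.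
- The Michael/aldol annulation is run with pyrrolidine and then KOH in EtOH, giving the racemic keto aldehyde F3 and the racemic enone F4.
- The (S)-enantiomer 6 is separated by preparative supercritical-fluid chromatography on an amylose carbamate chiral phase.

Step 7 (reduction of the hydrazone). Hydride transfer to the C3 hydrazone next to quaternary C4 may be too slow, returning hydrazone or giving elimination products. The fallback sets out from 9 and returns at 11, replacing the hydrazone path by radical deoxygenation.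
- NaBH4 (MeOH, 0 °C) reduces the C3 ketone to the secondary alcohol F5 (either C3 epimer serves).
- PhOC(S)Cl, pyridine and DMAP give the O-phenyl thionocarbonate F6.
- Bu3SnH and AIBN in toluene at 100 °C (Barton–McCombie) give 11.

**Further compounds**
F1 | step 5 | (S)-8-[(tert-butyldimethylsilyloxy)methyl]-6,8-dimethyl-1,4-dioxaspiro[4.5]dec-6-ene | CC1=C[C@@](C)(CO[Si](C)(C)C(C)(C)C)CCC12OCCO2
F2 | step 5 | C3 ethylene ketal of cycloadduct 9 | CC(=O)O[C@H]1C=C(C)[C@@H](O[Si](C)(C)C(C)(C)C)[C@@]2(C)C3(OCCO3)CC[C@](C)(CO[Si](C)(C)C(C)(C)C)[C@@H]12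
F3 | step 3 | racemic 2-[(tert-butyldimethylsilyloxy)methyl]-2-methyl-5-oxoheptanal | O=CC(C)(CO[Si](C)(C)C(C)(C)C)CCC(=O)CC
F4 | step 3 | racemic 4-[(tert-butyldimethylsilyloxy)methyl]-2,4-dimethylcyclohex-2-en-1-one | CC1=CC(C)(CO[Si](C)(C)C(C)(C)C)CCC1=O
F5 | step 7 | C3 alcohol of cycloadduct 9 (C3 epimers) | CC(=O)O[C@H]1C=C(C)[C@@H](O[Si](C)(C)C(C)(C)C)[C@@]2(C)C(O)CC[C@](C)(CO[Si](C)(C)C(C)(C)C)[C@@H]12
F6 | step 7 | C3 O-phenyl thionocarbonate | CC(=O)O[C@H]1C=C(C)[C@@H](O[Si](C)(C)C(C)(C)C)[C@@]2(C)C(OC(=S)Oc3ccccc3)CC[C@](C)(CO[Si](C)(C)C(C)(C)C)[C@@H]12
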